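**Retrosynthetic overview**
1. Target 20 ⇐ diketone 16 by exo-Mannich at C-16, face-selective reduction of the C-12 ketone, then amine elimination to the 16-methylene.
2. 16 ⇐ acid unmasking of pentacyclic photoadduct 14: the methoxycyclopropane gives the C-12 ketone and Δ8(9), the ketal phosphate gives the C-15 ketone and 1α-OH.
3. 14 ⇐ intramolecular arene–alkene meta-photocycloaddition of anisole 13, whose C-1 acetate has been turned into a 1-alkoxyvinyl phosphate tether; three rings form at once and C-11/C-13 are set.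
4. Tricyclic diol 11 (rings A/B plus the aromatic ring) ⇐ epoxide–arene closure of ring B from cis-epoxy alcohol 10.
5. 10 ⇐ (R)-α-cyclocitral 7 + 4-methoxybenzyl Grignard; C-5 comes from CBS reduction of enone 1 and Still–Wittig chirality transfer. Ring order: A (bought) → B → bridged C/D bicycle.

Assumption: atoms are numbered as in the target skeleton (rings A/B C-1 to C-10, C-8=C-9, bridgeheads C-11 and C-13, one-carbon bridge C-12, two-carbon bridge C-15/C-16, exocyclic C-17, angular methyl C-20); α is the face of C-20, β the face of H-5 and of the C-15/C-16 bridge. The route is a paper design and has not been tested experimentally.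

**Step 1**
Reactants: 1 2,4,4-trimethylcyclohex-2-en-1-one
Product: 2 (S)-2,4,4-trimethylcyclohex-2-en-1-ol
Conditions: (R)-Me-CBS (10 mol %), BH3·SMe2, THF, −20 °C
Reagents that add atoms: none
Why: Corey–Bakshi–Shibata 1,2-reduction in which the 2-methylvinyl arm acts as the large group, so the (R)-catalyst gives the (S)-carbinol whose chirality is later relayed to C-5.

**Step 2**
Reactants: 2 (S)-2,4,4-trimethylcyclohex-2-en-1-ol; 3 tributyl(iodomethyl)stannane
Product: 4 tributyl({[(1S)-2,4,4-trimethylcyclohex-2-en-1-yl]oxy}methyl)stannane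
Conditions: KH, 18-crown-6 (cat.), THF, 0 °C → rt
Reagents that add atoms: none
Why: Williamson etherification of the potassium alkoxide with the primary iodide, leaving the stereocentre untouched.

**Step 3**
Reactants: 4 stannylmethyl ether
Product: 6 [(1R)-2,6,6-trimethylcyclohex-2-en-1-yl]methanol, via lithiomethyl ether 5 (not isolated)
Conditions: n-BuLi, THF, −78 → −20 °C; then H2O
Reagents that add atoms: none
Why: Still–Wittig [2,3]-sigmatropic rearrangement after Sn–Li exchange, which is suprafacial so the C–O bond of 4 is replaced by a C–C bond on the same ring face at the former alkene terminus, giving (R) at C-5 and moving the alkene to C-1=C-10.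

**Step 4**
Reactants: 6 (R)-α-cyclogeraniol
Product: 7 (1R)-2,6,6-trimethylcyclohex-2-ene-1-carbaldehyde ((R)-α-cyclocitral)
Conditions: TEMPO (10 mol %), PhI(OAc)2, CH2Cl2, rt
Reagents that add atoms: none
Why: TEMPO/PhI(OAc)2 oxidation of the primary alcohol under near-neutral conditions, which avoids epimerisation or conjugation of the β,γ-unsaturated aldehyde.

**Step 5**
Reactants: 7 (R)-α-cyclocitral; 8 (4-methoxybenzyl)magnesium chloride
Product: 9 (1S)-2-(4-methoxyphenyl)-1-[(1R)-2,6,6-trimethylcyclohex-2-en-1-yl]ethan-1-ol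
Conditions: THF, −78 °C; then H2O
Reagents that add atoms: none
Why: Grignard addition under Felkin–Anh control, with the quaternary C-4 anti to the nucleophile, giving the (S)-carbinol that becomes the 6α-oxygen.

**Step 6**
Reactants: 9 homoallylic alcohol
Product: 10 (1S)-2-(4-methoxyphenyl)-1-[(1R,2S,6S)-1,3,3-trimethyl-7-oxabicyclo[4.1.0]heptan-2-yl]ethan-1-ol (epoxide cis to the side chain)
Conditions: VO(acac)2 (5 mol %), t-BuOOH, CH2Cl2, 0 °C → rt
Reagents that add atoms: tert-butyl hydroperoxide, CC(C)(C)OO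
Why: hydroxyl-directed vanadium epoxidation of the homoallylic alcohol delivers oxygen to the ring face carrying the side chain (α), which fixes the future 1α-oxygen.

**Step 7**
Reactants: 10 cis-epoxy alcohol
Product: 11 (4bR,5S,8aR,9S)-3-methoxy-4b,8,8-trimethyl-4b,5,6,7,8,8a,9,10-octahydrophenanthrene-5,9-diol (1α,6α-diol; C-20 α, H-5 β)
Conditions: InBr3 (20 mol %), CH2Cl2, −20 °C → rt
Reagents that add atoms: none
Why: Lewis-acid epoxide–arene Friedel–Crafts cyclisation (6-exo) at the tertiary epoxide carbon C-10, where the arene enters anti to the C–O bond through a chair with the side chain equatorial, giving the trans A/B fusion, the α C-20 methyl and the 1α-OH.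

**Step 8**
Reactants: 11 tricyclic diol
Product: 12 1α,6α-diacetate of 11
Conditions: Ac2O, DMAP (cat.), pyridine, 60 °C
Reagents that add atoms: acetic anhydride, CC(=O)OC(C)=O
Why: DMAP-catalysed acylation of both hindered secondary alcohols with no change at any stereocentre.

**Step 9**
Reactants: 12 diacetate
Product: 13 1α,6α-bis{[1-(diethoxyphosphoryloxy)ethenyl]oxy} derivative (both acetates as 1-alkoxyvinyl diethyl phosphates)
Conditions: KHMDS (2.4 equiv), HMPA, THF, −78 °C; ClP(O)(OEt)2
Reagents that add atoms: diethyl chlorophosphate, CCOP(=O)(Cl)OCC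
Why: O-phosphorylation of the potassium ester enolates (ketene acetal phosphate formation), which K+/HMPA favours over C-attack, puts an electron-rich alkene three atoms from C-9 on the C-1 oxygen.

**Step 10 (key step)**
Reactants: 13 bis(ketene acetal phosphate)
Product: 14 pentacyclic meta-photocycloadduct (new bonds C-15–C-11 and C-16–C-13 on the β-face, cyclopropane C-12–C-13–C-14, Δ8(9), 12-OMe; C-15 bears the exo phosphate and the endo O-link to C-1)
Conditions: hν (254 nm, quartz), degassed cyclohexane (2 mM), rt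
Reagents that add atoms: none
Why: Proposed new method: the S1 anisole ring and the tethered 1-alkoxyvinyl phosphate form an exciplex that bonds C-15 to C-11 and C-16 to C-13 (both ortho to OMe, which stabilises the bridging C-12), and the C-12/allyl biradical closes at the unhindered C-14, so the five-membered D ring, the cyclopropane and the tether ring form in one operation, while the C-1 tether fixes the regiochemistry and delivers the alkene to the β-face anti to the axial C-20 methyl, setting C-11 and C-13; the closest known reaction type is the intramolecular arene–alkene meta-photocycloaddition of alkoxyarenes with tethered enol ethers, and only the enol-phosphate alkene is new.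

**Step 11**
Reactants: 14 photoadduct
Product: 15 6α-acetoxy-1α-hydroxy-17-nor-12,15-dione (bicyclo[3.2.1]oct-2-ene-6,8-dione C/D unit, Δ8(9), C-14 and C-16 CH2)
Conditions: 1 M HCl, THF, 0 °C → rt
Reagents that add atoms: water, O
Why: acidolysis of a 1-methoxy meta-adduct (protonation at C-14 with C-12–C-14 cleavage) gives the bridging C-12 ketone with the tetrasubstituted Δ8(9) alkene retained, while hydrolysis of the ketal phosphate releases the C-15 ketone and 1α-OH and the spectator ketene acetal phosphate returns the 6α-acetate; C-11 and C-13 are bridgeheads and cannot epimerise.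

**Step 12**
Reactants: 15 hydroxy diketone
Product: 16 1α,6α-diacetoxy-17-nor-12,15-dione
Conditions: Ac2O, DMAP (cat.), pyridine, rt
Reagents that add atoms: acetic anhydride, CC(=O)OC(C)=O
Why: acylation of the only free hydroxyl (any ring-chain hemiketal form of 15 is funnelled to the open acetate), with both ketones inert because neither has an enolisable bridgehead.

**Step 13**
Reactants: 16 diacetoxy diketone
Product: 18 16-exo-(dimethylaminomethyl)-12-hydroxy-15-ketone (12-OH syn to the C-15/C-16 bridge), via Mannich base 17 (not isolated)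
Conditions: LiHMDS (1.05 equiv), THF, −78 °C; Me2N=CH2+ I−; then LiAlH(Ot-Bu)3, −78 → −30 °C; H2O
Reagents that add atoms: Eschenmoser's salt, C[N+](C)=C.[I-]
Why: Mannich reaction of the only possible enolate (C-16) on its open exo face, after which the exo aminomethyl group screens the two-carbon-bridge face of the strained C-12 ketone so the bulky hydride enters from the Δ8(9) side and gives the (12S)-alcohol, while the α-branched C-15 ketone and the acetates are left alone.

**Step 14**
Reactants: 18 amino alcohol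
Product: 20 1α,6α-diacetoxyjungermannenone C, via ammonium iodide 19 (not isolated)
Conditions: MeI, CH2Cl2, rt; then aq NaHCO3
Reagents that add atoms: none
Why: N-methylation and E1cB elimination of trimethylamine (Mannich-base methylenation) give the 16-methylene-15-ketone and remove the temporary C-16 stereocentre.

**Compound list**
1 | 2,4,4-trimethylcyclohex-2-en-1-one | CC1=CC(C)(C)CCC1=O | starting material
2 | (S)-2,4,4-trimethylcyclohex-2-en-1-ol | O[C@H]1CCC(C)(C)C=C1C | intermediate
3 | tributyl(iodomethyl)stannane | CCCC[Sn](CCCC)(CCCC)CI | starting material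
4 | tributyl({[(1S)-2,4,4-trimethylcyclohex-2-en-1-yl]oxy}methyl)stannane | CCCC[Sn](CCCC)(CCCC)CO[C@H]1CCC(C)(C)C=C1C | intermediate
5 | {[(1S)-2,4,4-trimethylcyclohex-2-en-1-yl]oxy}methyllithium | [Li]CO[C@H]1CCC(C)(C)C=C1C | intermediate (not isolated)
6 | [(1R)-2,6,6-trimethylcyclohex-2-en-1-yl]methanol | OC[C@H]1C(C)=CCCC1(C)C | intermediate
7 | (1R)-2,6,6-trimethylcyclohex-2-ene-1-carbaldehyde | O=C[C@H]1C(C)=CCCC1(C)C | intermediate
8 | (4-methoxybenzyl)magnesium chloride | COc1ccc(C[Mg]Cl)cc1 | starting material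
9 | (1S)-2-(4-methoxyphenyl)-1-[(1R)-2,6,6-trimethylcyclohex-2-en-1-yl]ethan-1-ol | COc1ccc(C[C@H](O)[C@H]2C(C)=CCCC2(C)C)cc1 | intermediate
10 | (1S)-2-(4-methoxyphenyl)-1-[(1R,2S,6S)-1,3,3-trimethyl-7-oxabicyclo[4.1.0]heptan-2-yl]ethan-1-ol | COc1ccc(C[C@H](O)[C@@H]2C(C)(C)CC[C@@H]3O[C@]23C)cc1 | intermediate
11 | (4bR,5S,8aR,9S)-3-methoxy-4b,8,8-trimethyl-4b,5,6,7,8,8a,9,10-octahydrophenanthrene-5,9-diol | COc1ccc2C[C@H](O)[C@@H]3C(C)(C)CC[C@H](O)[C@@]3(C)c2c1 | intermediate
12 | 1α,6α-diacetate of 11 | COc1ccc2C[C@H](OC(C)=O)[C@@H]3C(C)(C)CC[C@H](OC(C)=O)[C@@]3(C)c2c1 | intermediate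
13 | 1α,6α-bis{[1-(diethoxyphosphoryloxy)ethenyl]oxy} analogue of 12 | COc1ccc2C[C@H](OC(=C)OP(=O)(OCC)OCC)[C@@H]3C(C)(C)CC[C@H](OC(=C)OP(=O)(OCC)OCC)[C@@]3(C)c2c1 | intermediate
14 | meta-photocycloadduct (C-15–C-11 and C-16–C-13 bonds β, cyclopropane C-12/C-13/C-14, Δ8(9), 12-OMe, C-15 ketal phosphate O-linked to C-1) | C1[C@@]2(OP(=O)(OCC)OCC)[C@@H]3C4=C(C[C@H](OC(=C)OP(=O)(OCC)OCC)[C@@H]5C(C)(C)CC[C@H](O2)[C@@]45C)[C@@H]6[C@H]1[C@]36OC | intermediate
15 | 6α-acetoxy-1α-hydroxy-17-nor-12,15-dione | C1C(=O)[C@@H]2C3=C(C[C@H](OC(C)=O)[C@@H]4C(C)(C)CC[C@H](O)[C@@]34C)C[C@H]1C2=O | intermediate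
16 | 1α,6α-diacetoxy-17-nor-12,15-dione | C1C(=O)[C@@H]2C3=C(C[C@H](OC(C)=O)[C@@H]4C(C)(C)CC[C@H](OC(C)=O)[C@@]34C)C[C@H]1C2=O | intermediate
17 | 16-exo-(dimethylaminomethyl) derivative of 16 | CN(C)C[C@H]1C(=O)[C@@H]2C3=C(C[C@H](OC(C)=O)[C@@H]4C(C)(C)CC[C@H](OC(C)=O)[C@@]34C)C[C@H]1C2=O | intermediate (not isolated)
18 | 16-exo-(dimethylaminomethyl)-12-hydroxy-15-ketone (12S) | CN(C)C[C@H]1C(=O)[C@@H]2C3=C(C[C@H](OC(C)=O)[C@@H]4C(C)(C)CC[C@H](OC(C)=O)[C@@]34C)C[C@H]1[C@@H]2O | intermediate
19 | trimethylammonium iodide of 18 | C[N+](C)(C)C[C@H]1C(=O)[C@@H]2C3=C(C[C@H](OC(C)=O)[C@@H]4C(C)(C)CC[C@H](OC(C)=O)[C@@]34C)C[C@H]1[C@@H]2O.[I-] | intermediate (not isolated)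
20 | 1α,6α-diacetoxyjungermannenone C (1S,5R,6S,10R,11R,12S,13R) | C=C1C(=O)[C@@H]2C3=C(C[C@H](OC(C)=O)[C@@H]4C(C)(C)CC[C@H](OC(C)=O)[C@@]34C)C[C@H]1[C@@H]2O | target

**Total step count:** 14. **Longest linear sequence:** 14 (from 1; compounds 3 and 8 are bought).

**Steps most likely to fail**

Step 10 (photocycloaddition; the alkene class is untested, and ortho addition or reaction of the C-6 arm could compete). The fallback leaves at 12 and returns at 20; it gives up the tether and uses a symmetric alkene so that regiochemistry is not an issue. Diacetate 12 is irradiated at 254 nm with excess 2,2-dimethyl-1,3-dioxole, and OMe-directed addition across C-11/C-13 from the β-face gives the exo-acetonide adduct F1. PPTS in wet acetone opens only the methoxycyclopropane to the 12-ketone acetonide F2. NaBH4 attacks from the Δ8(9) side, the other face being blocked by the exo dioxolane, to give the 12-alcohol F3. TBSOTf/2,6-lutidine gives the 12-O-TBS acetonide F4, and 80 % AcOH removes the acetonide to give the 15,16-diol F5. DMSO/TFAA then Et3N gives the 15,16-dione F6, and one equivalent of Ph3P=CH2 olefinates the less hindered C-16 carbonyl to the 12-O-TBS enone F7. HF·pyridine then gives 20.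

Step 7 (epoxide–arene closure meta to OMe; hydride shift to the C-1 ketone may win).

Step 13 (the Mannich base may eliminate or direct hydride before the C-12 reduction). The fallback leaves at 16 and returns at 18; it separates the blocking group from the methylene source. Diketone 16 with LiHMDS/PhSeCl gives the 16-exo-phenylselenide F8, which cannot eliminate. LiAlH(Ot-Bu)3 then gives the 12-alcohol F9, and Bu3SnH/AIBN removes selenium to give the 12-hydroxy-15-ketone F10. LiHMDS (2.1 equiv) and Eschenmoser's salt convert it into amino alcohol 18 for step 14.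

**Further compounds**
F1 | step 10 | 15,16-exo-acetonide meta-photocycloadduct of 12 | CC1(C)O[C@H]2[C@@H](O1)[C@@H]3C4=C(C[C@H](OC(C)=O)[C@@H]5C(C)(C)CC[C@H](OC(C)=O)[C@@]45C)[C@@H]6[C@H]2[C@]36OC
F2 | step 10 | 12-ketone 15,16-acetonide, Δ8(9) | CC1(C)O[C@H]2[C@@H](O1)[C@@H]3C4=C(C[C@H](OC(C)=O)[C@@H]5C(C)(C)CC[C@H](OC(C)=O)[C@@]45C)C[C@H]2C3=O
F3 | step 10 | 12-alcohol 15,16-acetonide | CC1(C)O[C@H]2[C@@H](O1)[C@@H]3C4=C(C[C@H](OC(C)=O)[C@@H]5C(C)(C)CC[C@H](OC(C)=O)[C@@]45C)C[C@H]2[C@@H]3O
F4 | step 10 | 12-O-TBS 15,16-acetonide | CC1(C)O[C@H]2[C@@H](O1)[C@@H]3C4=C(C[C@H](OC(C)=O)[C@@H]5C(C)(C)CC[C@H](OC(C)=O)[C@@]45C)C[C@H]2[C@@H]3O[Si](C)(C)C(C)(C)C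
F5 | step 10 | 12-O-TBS 15,16-diol | O[C@H]1[C@@H](O)[C@@H]2C3=C(C[C@H](OC(C)=O)[C@@H]4C(C)(C)CC[C@H](OC(C)=O)[C@@]34C)C[C@H]1[C@@H]2O[Si](C)(C)C(C)(C)C
F6 | step 10 | 12-O-TBS 15,16-dione | O=C1C(=O)[C@@H]2C3=C(C[C@H](OC(C)=O)[C@@H]4C(C)(C)CC[C@H](OC(C)=O)[C@@]34C)C[C@H]1[C@@H]2O[Si](C)(C)C(C)(C)C
F7 | step 10 | 12-O-TBS ether of 20 | C=C1C(=O)[C@@H]2C3=C(C[C@H](OC(C)=O)[C@@H]4C(C)(C)CC[C@H](OC(C)=O)[C@@]34C)C[C@H]1[C@@H]2O[Si](C)(C)C(C)(C)C
F8 | step 13 | 16-exo-phenylselanyl derivative of 16 | c1ccccc1[Se][C@H]2C(=O)[C@@H]3C4=C(C[C@H](OC(C)=O)[C@@H]5C(C)(C)CC[C@H](OC(C)=O)[C@@]45C)C[C@H]2C3=O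
F9 | step 13 | 16-exo-phenylselanyl-12-hydroxy-15-ketone | c1ccccc1[Se][C@H]2C(=O)[C@@H]3C4=C(C[C@H](OC(C)=O)[C@@H]5C(C)(C)CC[C@H](OC(C)=O)[C@@]45C)C[C@H]2[C@@H]3O
F10 | step 13 | 1α,6α-diacetoxy-12-hydroxy-17-nor-15-ketone | C1C(=O)[C@@H]2C3=C(C[C@H](OC(C)=O)[C@@H]4C(C)(C)CC[C@H](OC(C)=O)[C@@]34C)C[C@H]1[C@@H]2O
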